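## Retrosynthetic overview

- **Feature:** on ring A the pyran oxygen O1 sits on C8a, para to the acyl-bearing C6, and C4a carries the C4 methylene. O1 therefore maps onto the 4-OH of 2,4,6-trihydroxyacetophenone, the most acidic and least hindered of its three hydroxyls.
- **Endgame:** the three phenols are released from MOM ethers. The C3–C4 single bond comes from the cis-disubstituted alkene of a 2H-chromene, reduced beside the trisubstituted prenyl alkene.
- **Key disconnection:** C4–C4a of the chromene leads back to the aryl 1,1-dimethylpropargyl ether of the complete dihydrochalcone (propargyl Claisen, hydrogen shift, oxa-6π closure).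
- **Chain:** the three-carbon chain is cut at Cα–Cβ, giving the enolate of the ring A methyl ketone and a ring B benzylic bromide made from 4-hydroxybenzaldehyde by C-prenylation.
- **Ring order:** rings A and B are bought, and the pyran ring is the only ring formed, in step 8.

Key step: step 8

Remark: the target has no stereocentre and no stereodefined alkene, so the route carries no stereochemical task.

## Route

Step 1
Reactants: 1 phloroacetophenone (2,4,6-trihydroxyacetophenone); 2 tertiary propargylic chloride 3-chloro-3-methylbut-1-yne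
Product: 3 para ether 1-[2,6-dihydroxy-4-(2-methylbut-3-yn-2-yloxy)phenyl]ethan-1-one
Conditions: 2 (1.1 equiv), DBU (1.2 equiv), CuCl2·2H2O (1 mol %), MeCN, 0 °C to rt, Ar
Reagents that add atoms: none
Why: Copper-catalysed propargylic etherification (a Williamson-type O-alkylation through a copper allenylidene) should occur at the 4-OH, which is the most acidic and least hindered hydroxyl, whereas the two ortho hydroxyls share the hydrogen bond to the carbonyl oxygen and are shielded by the acetyl group against a tertiary electrophile.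

Step 2
Reactants: 3 para ether 1-[2,6-dihydroxy-4-(2-methylbut-3-yn-2-yloxy)phenyl]ethan-1-one
Product: 4 ring A ketone 1-[2,6-bis(methoxymethoxy)-4-(2-methylbut-3-yn-2-yloxy)phenyl]ethan-1-one
Conditions: NaH (2.4 equiv), MOMCl (2.6 equiv), DMF, 0 °C to rt
Reagents that add atoms: chloromethyl methyl ether (MOMCl), COCCl
Why: Williamson-type MOM ether formation with the irreversible base NaH breaks the intramolecular hydrogen bond and caps both ortho phenoxides, while the tertiary propargyl ether and the alkyne C–H are inert under these conditions.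

Step 3
Reactants: 5 4-hydroxybenzaldehyde; 6 prenyl bromide (1-bromo-3-methylbut-2-ene)
Product: 7 prenyl phenol 4-hydroxy-3-(3-methylbut-2-en-1-yl)benzaldehyde
Conditions: KOH (1.1 equiv), H2O, 6 (1.0 equiv), rt
Reagents that add atoms: none
Why: Ortho C-alkylation of an ambident phenoxide in water, where hydrogen bonding masks the oxygen, is the established direct C-prenylation of this aldehyde, and phenol 7 is separated from neutral O-alkylated material by extraction into base.

Step 4
Reactants: 7 prenyl phenol 4-hydroxy-3-(3-methylbut-2-en-1-yl)benzaldehyde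
Product: 8 ring B aldehyde 4-(methoxymethoxy)-3-(3-methylbut-2-en-1-yl)benzaldehyde
Conditions: MOMCl (1.5 equiv), iPr2NEt (2 equiv), CH2Cl2, 0 °C to rt
Reagents that add atoms: chloromethyl methyl ether (MOMCl), COCCl
Why: Standard MOM protection of an unhindered acidic phenol removes the proton that would quench the enolate of step 7 and matches the ring A protecting groups, so that one acid step frees all three phenols.

Step 5
Reactants: 8 ring B aldehyde 4-(methoxymethoxy)-3-(3-methylbut-2-en-1-yl)benzaldehyde
Product: 9 benzylic alcohol [4-(methoxymethoxy)-3-(3-methylbut-2-en-1-yl)phenyl]methanol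
Conditions: NaBH4, MeOH, 0 °C
Reagents that add atoms: none
Why: Borohydride reduction of an aromatic aldehyde is fast and leaves the isolated alkene and the acetal untouched.

Step 6
Reactants: 9 benzylic alcohol [4-(methoxymethoxy)-3-(3-methylbut-2-en-1-yl)phenyl]methanol
Product: 10 benzylic bromide 4-(bromomethyl)-1-(methoxymethoxy)-2-(3-methylbut-2-en-1-yl)benzene
Conditions: CBr4 (1.2 equiv), PPh3 (1.25 equiv), CH2Cl2, 0 °C; short plug filtration, used at once
Reagents that add atoms: carbon tetrabromide, BrC(Br)(Br)Br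
Why: The Appel bromination runs under essentially neutral conditions, so neither the acid-labile MOM acetal nor the prenyl alkene is exposed to HBr.

Step 7
Reactants: 4 ring A ketone 1-[2,6-bis(methoxymethoxy)-4-(2-methylbut-3-yn-2-yloxy)phenyl]ethan-1-one; 10 benzylic bromide 4-(bromomethyl)-1-(methoxymethoxy)-2-(3-methylbut-2-en-1-yl)benzene
Product: 12 propargyl ether dihydrochalcone 1-[2,6-bis(methoxymethoxy)-4-(2-methylbut-3-yn-2-yloxy)phenyl]-3-[4-(methoxymethoxy)-3-(3-methylbut-2-en-1-yl)phenyl]propan-1-one, via lithium enolate 11 (not isolated)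
Conditions: 4 (1.2 equiv), LiN(SiMe3)2 (1.2 equiv), THF, −78 °C; then 10 (1.0 equiv), −78 to 0 °C
Reagents that add atoms: none
Why: SN2 alkylation of a kinetic lithium enolate should work because the ketone α-C–H is several pK units more acidic than the alkyne C–H, the doubly ortho-substituted carbonyl resists self-aldol reaction, and keeping the reactive benzylic bromide as the limiting partner at low temperature restrains a second alkylation.

Step 8
Reactants: 12 propargyl ether dihydrochalcone 1-[2,6-bis(methoxymethoxy)-4-(2-methylbut-3-yn-2-yloxy)phenyl]-3-[4-(methoxymethoxy)-3-(3-methylbut-2-en-1-yl)phenyl]propan-1-one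
Product: 16 linear chromene 1-[5,7-bis(methoxymethoxy)-2,2-dimethyl-2H-chromen-6-yl]-3-[4-(methoxymethoxy)-3-(3-methylbut-2-en-1-yl)phenyl]propan-1-one, via allenyl dienone 13 (not isolated), via allenylphenol 14 (not isolated), via ortho-quinone methide 15 (not isolated)
Conditions: o-xylene (degassed, 0.05 M), 145 °C, Ar
Reagents that add atoms: none
Why: Heating starts an aromatic propargyl Claisen rearrangement in which the terminal alkyne carbon bonds to a free ortho carbon of ring A while the O–CMe2 bond breaks, giving allenyl dienone 13, which tautomerises to allenylphenol 14. A 1,5-hydrogen shift from the phenol oxygen to the central allene carbon then gives the Z ortho-quinone methide 15. The pyran ring closes by a thermally allowed oxa-6π electrocyclisation of the O=C–C=C–C=C unit of 15, with the carbonyl oxygen bonding to CMe2, so the only net new skeletal bond is C4–C4a and the oxygen that left the CMe2 carbon returns to it. This is the standard thermal conversion of aryl 1,1-dimethylpropargyl ethers into 2,2-dimethyl-2H-chromenes, helped here by the gem-dimethyl group and by the two alkoxy groups that activate the reacting carbon. No stereocentre is formed. The step needs linear rather than angular closure, which the substrate secures because the symmetric 2,6-bis(MOM) pattern makes both ortho carbons lead to the same product and leaves only the para oxygen free to become the quinone methide oxygen.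

Step 9
Reactants: 16 linear chromene 1-[5,7-bis(methoxymethoxy)-2,2-dimethyl-2H-chromen-6-yl]-3-[4-(methoxymethoxy)-3-(3-methylbut-2-en-1-yl)phenyl]propan-1-one
Product: 17 protected chroman 1-[5,7-bis(methoxymethoxy)-2,2-dimethyl-3,4-dihydro-2H-chromen-6-yl]-3-[4-(methoxymethoxy)-3-(3-methylbut-2-en-1-yl)phenyl]propan-1-one
Conditions: H2 (1 atm), RhCl(PPh3)3 (5 mol %), toluene–EtOH 1:1, rt; stopped after uptake of one equivalent
Reagents that add atoms: none
Why: Homogeneous hydrogenation with RhCl(PPh3)3 is governed by alkene coordination and reduces cis-disubstituted ring alkenes, even next to a quaternary carbon as in the 1,2-alkene of steroidal 1,4-dien-3-ones, much faster than trisubstituted alkenes, so C3=C4 should be saturated while the prenyl alkene, the ketone and the MOM ethers remain.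

Step 10
Reactants: 17 protected chroman 1-[5,7-bis(methoxymethoxy)-2,2-dimethyl-3,4-dihydro-2H-chromen-6-yl]-3-[4-(methoxymethoxy)-3-(3-methylbut-2-en-1-yl)phenyl]propan-1-one
Product: 18 target 1-(5,7-dihydroxy-2,2-dimethyl-3,4-dihydro-2H-chromen-6-yl)-3-[4-hydroxy-3-(3-methylbut-2-en-1-yl)phenyl]propan-1-one
Conditions: conc. HCl (cat.), MeOH, 40 °C
Reagents that add atoms: none
Why: Acid-catalysed acetal exchange with methanol removes all three MOM groups under conditions commonly used for prenylated phenols, which are too mild to protonate the prenyl alkene and cyclise it onto the neighbouring ring B phenol.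

## Compound list

1 | 2,4,6-trihydroxyacetophenone | CC(=O)c1c(O)cc(O)cc1O | starting material
2 | 3-chloro-3-methylbut-1-yne | C#CC(C)(C)Cl | starting material
3 | 1-[2,6-dihydroxy-4-(2-methylbut-3-yn-2-yloxy)phenyl]ethan-1-one | CC(=O)c1c(O)cc(OC(C)(C)C#C)cc1O | intermediate
4 | 1-[2,6-bis(methoxymethoxy)-4-(2-methylbut-3-yn-2-yloxy)phenyl]ethan-1-one | CC(=O)c1c(OCOC)cc(OC(C)(C)C#C)cc1OCOC | intermediate
5 | 4-hydroxybenzaldehyde | O=Cc1ccc(O)cc1 | starting material
6 | prenyl bromide (1-bromo-3-methylbut-2-ene) | CC(C)=CCBr | starting material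
7 | 4-hydroxy-3-(3-methylbut-2-en-1-yl)benzaldehyde | CC(C)=CCc1cc(C=O)ccc1O | intermediate
8 | 4-(methoxymethoxy)-3-(3-methylbut-2-en-1-yl)benzaldehyde | CC(C)=CCc1cc(C=O)ccc1OCOC | intermediate
9 | [4-(methoxymethoxy)-3-(3-methylbut-2-en-1-yl)phenyl]methanol | CC(C)=CCc1cc(CO)ccc1OCOC | intermediate
10 | 4-(bromomethyl)-1-(methoxymethoxy)-2-(3-methylbut-2-en-1-yl)benzene | CC(C)=CCc1cc(CBr)ccc1OCOC | intermediate
11 | lithium enolate of 4 (not isolated) | C=C([O-])c1c(OCOC)cc(OC(C)(C)C#C)cc1OCOC.[Li+] | intermediate
12 | 1-[2,6-bis(methoxymethoxy)-4-(2-methylbut-3-yn-2-yloxy)phenyl]-3-[4-(methoxymethoxy)-3-(3-methylbut-2-en-1-yl)phenyl]propan-1-one | C#CC(C)(C)Oc1cc(OCOC)c(C(=O)CCc2ccc(OCOC)c(CC=C(C)C)c2)c(OCOC)c1 | intermediate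
13 | 3,5-bis(methoxymethoxy)-4-{3-[4-(methoxymethoxy)-3-(3-methylbut-2-en-1-yl)phenyl]propanoyl}-6-(3-methylbuta-1,2-dien-1-yl)cyclohexa-2,4-dien-1-one, racemic (not isolated) | O=C1C=C(OCOC)C(C(=O)CCc2ccc(OCOC)c(CC=C(C)C)c2)=C(OCOC)C1C=C=C(C)C | intermediate
14 | 1-[4-hydroxy-2,6-bis(methoxymethoxy)-3-(3-methylbuta-1,2-dien-1-yl)phenyl]-3-[4-(methoxymethoxy)-3-(3-methylbut-2-en-1-yl)phenyl]propan-1-one (not isolated) | CC(C)=C=Cc1c(O)cc(OCOC)c(C(=O)CCc2ccc(OCOC)c(CC=C(C)C)c2)c1OCOC | intermediate
15 | (6Z)-3,5-bis(methoxymethoxy)-4-{3-[4-(methoxymethoxy)-3-(3-methylbut-2-en-1-yl)phenyl]propanoyl}-6-(3-methylbut-2-en-1-ylidene)cyclohexa-2,4-dien-1-one (not isolated) | CC(C)=C/C=C1\C(=O)C=C(OCOC)C(C(=O)CCc2ccc(OCOC)c(CC=C(C)C)c2)=C1OCOC | intermediate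
16 | 1-[5,7-bis(methoxymethoxy)-2,2-dimethyl-2H-chromen-6-yl]-3-[4-(methoxymethoxy)-3-(3-methylbut-2-en-1-yl)phenyl]propan-1-one | CC(C)=CCc1cc(CCC(=O)c2c(OCOC)cc3c(c2OCOC)C=CC(C)(C)O3)ccc1OCOC | intermediate
17 | 1-[5,7-bis(methoxymethoxy)-2,2-dimethyl-3,4-dihydro-2H-chromen-6-yl]-3-[4-(methoxymethoxy)-3-(3-methylbut-2-en-1-yl)phenyl]propan-1-one | CC(C)=CCc1cc(CCC(=O)c2c(OCOC)cc3c(c2OCOC)CCC(C)(C)O3)ccc1OCOC | intermediate
18 | 1-(5,7-dihydroxy-2,2-dimethyl-3,4-dihydro-2H-chromen-6-yl)-3-[4-hydroxy-3-(3-methylbut-2-en-1-yl)phenyl]propan-1-one | CC(C)=CCc1cc(CCC(=O)c2c(O)cc3c(c2O)CCC(C)(C)O3)ccc1O | target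

## Step count and risks

Total step count: 10.
Longest linear sequence: 8 steps (steps 3, 4, 5, 6, 7, 8, 9 and 10, from 5 to 18).

**Step 9, loss of chemoselectivity.** The chromene alkene is flanked by the quaternary C2 and the peri C5 OMOM group. It may therefore coordinate slowly to rhodium, so that the hydrogenation stalls or the prenyl alkene starts to be reduced as well.
- The fallback changes the order of events so that the chromene is reduced before any other alkene is present.
- It sets out from 4. Heating 4 in o-xylene at 145 °C runs the same Claisen cascade at the methyl ketone stage and gives 1-[5,7-bis(methoxymethoxy)-2,2-dimethyl-2H-chromen-6-yl]ethan-1-one F1.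
- Exhaustive hydrogenation (H2, Pd/C, EtOAc, rt) gives 1-[5,7-bis(methoxymethoxy)-2,2-dimethyl-3,4-dihydro-2H-chromen-6-yl]ethan-1-one F2.
- LiN(SiMe3)2 in THF at −78 °C converts F2 into the lithium enolate of the chroman ketone F3, which is alkylated with 10.
- The fallback comes back to the route at 17.

**Step 1, incomplete site selectivity.** A second etherification at an ortho hydroxyl, attack through a ring carbon of the phloroglucinol nucleus, or sluggish substitution at the tertiary centre may erode the supply of 3.
- The fallback relays the selectivity through a temporary protecting group, so that the propargylic chloride meets a substrate with a single free phenol.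
- It sets out from 1. Benzyl bromide (1.0 equiv) with K2CO3 in acetone gives 1-[4-(benzyloxy)-2,6-dihydroxyphenyl]ethan-1-one F4.
- NaH and MOMCl in DMF give 1-[4-(benzyloxy)-2,6-bis(methoxymethoxy)phenyl]ethan-1-one F5.
- Hydrogenolysis (H2, Pd/C, EtOAc) gives 1-[4-hydroxy-2,6-bis(methoxymethoxy)phenyl]ethan-1-one F6.
- Etherification of F6 with 2 (DBU, CuCl2·2H2O cat., MeCN, 0 °C) comes back to the route at 4.

**Step 7, double alkylation and loss of the electrophile.** Proton exchange between product and enolate may lead to a second benzylation, and the electron-rich benzylic bromide may decompose before it reacts.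
- The fallback replaces alkylation by condensation and conjugate reduction, which makes steps 5 and 6 unnecessary.
- It sets out from 4 and 8. Claisen–Schmidt condensation (KOH, EtOH, rt) gives (E)-1-[2,6-bis(methoxymethoxy)-4-(2-methylbut-3-yn-2-yloxy)phenyl]-3-[4-(methoxymethoxy)-3-(3-methylbut-2-en-1-yl)phenyl]prop-2-en-1-one F7.
- Catecholborane in THF at rt adds 1,4 to the s-cis enone through a six-membered transition state. At this temperature it is slow toward the terminal alkyne and the prenyl alkene. It gives the Z catechol boron enolate F8.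
- Hydrolysis of F8 with aqueous buffer comes back to the route at 12.

## Further compounds

F1 | step 9 | 1-[5,7-bis(methoxymethoxy)-2,2-dimethyl-2H-chromen-6-yl]ethan-1-one | CC(=O)c1c(OCOC)cc2c(c1OCOC)C=CC(C)(C)O2
F2 | step 9 | 1-[5,7-bis(methoxymethoxy)-2,2-dimethyl-3,4-dihydro-2H-chromen-6-yl]ethan-1-one | CC(=O)c1c(OCOC)cc2c(c1OCOC)CCC(C)(C)O2
F3 | step 9 | lithium enolate of the chroman ketone F2 | C=C([O-])c1c(OCOC)cc2c(c1OCOC)CCC(C)(C)O2.[Li+]
F4 | step 1 | 1-[4-(benzyloxy)-2,6-dihydroxyphenyl]ethan-1-one | CC(=O)c1c(O)cc(OCc2ccccc2)cc1O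
F5 | step 1 | 1-[4-(benzyloxy)-2,6-bis(methoxymethoxy)phenyl]ethan-1-one | CC(=O)c1c(OCOC)cc(OCc2ccccc2)cc1OCOC
F6 | step 1 | 1-[4-hydroxy-2,6-bis(methoxymethoxy)phenyl]ethan-1-one | CC(=O)c1c(OCOC)cc(O)cc1OCOC
F7 | step 7 | (E)-1-[2,6-bis(methoxymethoxy)-4-(2-methylbut-3-yn-2-yloxy)phenyl]-3-[4-(methoxymethoxy)-3-(3-methylbut-2-en-1-yl)phenyl]prop-2-en-1-one | C#CC(C)(C)Oc1cc(OCOC)c(C(=O)/C=C/c2ccc(OCOC)c(CC=C(C)C)c2)c(OCOC)c1
F8 | step 7 | Z catechol boron enolate, 2-{(Z)-1-[2,6-bis(methoxymethoxy)-4-(2-methylbut-3-yn-2-yloxy)phenyl]-3-[4-(methoxymethoxy)-3-(3-methylbut-2-en-1-yl)phenyl]prop-1-en-1-yloxy}-1,3,2-benzodioxaborole | C#CC(C)(C)Oc1cc(OCOC)c(c(OCOC)c1)/C(OB1Oc2ccccc2O1)=C/Cc1ccc(OCOC)c(CC=C(C)C)c1
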